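If I charged this flask and wanted its state at the end, the grey run was the one to read: grey is this very flask, followed so far.

| setting | grey | violet | flask |
|---|---|---|---|
| free monomer | 2.0 × 10⁻⁴ M | 2.0 × 10⁻⁴ M | 2.0 × 10⁻⁴ M |
| protic impurity | 0.020 mM | 0.020 mM | 0.0200 mM |
| pre-initiator | 2 µM | 1 µM | 2.0 µM |
| remark | the very flask that is asked about, followed so far | run made earlier |  |
| time |  |  | 2.5 min |

| run | time / s | monomer in chains / % | free monomer / % |
|---|---|---|---|
| grey | 10.0 | 2.7 | 87.5 |
| grey | 20.0 | 11.2 | 79.3 |
| grey | 30.0 | 23.4 | 65.5 |
| grey | 40.0 | 39.4 | 50.5 |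
| grey | 50.0 | 51.3 | 37.3 |
| grey | 60.0 | 63.8 | 26.9 |
| grey | 80.0 | 77.6 | 11.5 |
| violet | 10.0 | 0.4 | 88.7 |
| violet | 12.0 | 2.0 | 89.2 |
| violet | 15.0 | 3.4 | 87.4 |
| violet | 25.0 | 8.8 | 81.0 |
| violet | 40.0 | 22.7 | 66.0 |
| violet | 60.0 | 43.0 | 46.5 |

(readings scatter by 0.5 percentage points)

- the average divides the monomer in chains by the number of chains begun, living and dead together
- the earlier runs do not show the number of chains; that part of a forecast is a guess

- average number of monomer units in a chain (chains begun, living or dead) at 2.5 min
- part of the free monomer that has reacted at 2.5 min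

First I asked how much free monomer, M, was open to chains. At 80.0 s, M and monomer in chains together made 89.1% of the charge, so the rest had gone elsewhere.

Next I asked how fast M was going. Between the last two grey readings, ln M fell at 0.0425 s⁻¹; that slope is the pseudo-first-order constant κ of free monomer. Between 30.0 s and 50.0 s it had read 0.0282 s⁻¹, so κ was climbing through the run.

Then I asked what κ follows. Between 40.0 s and 60.0 s, grey's κ was 1.80 times that of the violet run, which held half the pre-initiator, so I read κ as a count of chain ends times a rate constant.

Holding κ constant for the remaining 70.0 s took M from 11.5% to 0.587%, so c came to 99.4%. I gave dp no number, because κ did not separate the count from the constant.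

The forecast gave 99.7%, against my 99.4%, and dp 350, of which it said: “which is a guess”.

The flask gave c = 99.4% and dp = 172, so the forecast's dp was twice the flask's.

    protic impurity + free monomer → quenched substrate (k = 20700 L mol⁻¹ s⁻¹)
    pre-initiator ⇌ initiator (K = 0.388, k = 0.0253 s⁻¹)
    free monomer + living end → monomer in chains + living end, rate k3*[living end]*[free monomer] (k = 41600 L mol⁻¹ s⁻¹)
    free monomer + initiator → living end + monomer in chains (k = 536 L mol⁻¹ s⁻¹)

At 2.50 min the flask held 1.04 × 10⁻⁶ M of living end, with 89.4% of the charge as monomer in chains. Dividing κ by k3 gave 1.02 × 10⁻⁶ M of chain ends, a reading from two scattered grey points for the stretch from 60.0 s to 80.0 s, not a count for 2.50 min. The same flask read at 40 s had 39.1% in chains; κ from the readings around that time gave 6.77 × 10⁻⁷ M of chain ends, hence 116 units, and its simulated dp was 115.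

The earlier runs and the new flask come from a simulation on assumed constants, noise included.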